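## Analysis of the target

The target is a hexasubstituted benzene: C1 carries the formyl group, C2, C3 and C6 carry bromine, and C4 and C5 carry the two hydroxyls of a catechol. It has no stereocentre, so the whole difficulty is the order of six substituents around one ring. The catechol is the sensitive part: it is acidic, it is oxidised to the ortho-quinone by air under base and by halogenating agents, and its free hydroxyls do not tolerate organometallic reagents. The aldehyde can be lost by ipso substitution under electrophilic bromination, and the three aryl bromides rule out hydrogenolysis and uncontrolled halogen–metal exchange. A stepwise bromination of a catechol aldehyde would have to steer three brominations by competing directing effects on an ever more crowded ring. The strategy rests on the edge C3(Br)–C4(OH)–C5(OH)–C6(Br): without its oxygens it is 1,4-dibromobenzene, and the two oxygens sit on one CH–CH edge between the bromines, which is where toluene dioxygenase adds O2. The remaining atoms C1 and C2 are then the two equivalent C–H of a symmetric dibromocatechol, so the third bromine and the formyl group can be added one after the other without any regiochemical choice.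

## Retrosynthetic reasoning

**14 ⇒ 12 (the two O–CH3 bonds).** The last step only unmasks the catechol of target 14 from its dimethyl ether 12. The catechol is kept masked to the end because the free bromocatechol is the most acidic and most oxidation-prone form of the ring and cannot pass through an organolithium step. The forward reaction must cleave two hindered methyl ethers without touching the aldehyde or the three C–Br bonds; a boron Lewis acid does this through the cyclic borate 13.

**12 ⇒ 8 + 9 (the C1–CHO bond).** The tribromide 8 has a single C–H, and it lies between two bromine-bearing carbons. Cutting the formyl carbon off here means there is no second position at which it could enter. The C–H is also acidic enough for amide-base deprotonation, so the ring carbon acts as the nucleophile (aryllithium 10) towards the formamide 9, and the tetrahedral adduct 11 holds the aldehyde oxidation level until work-up. Electrophilic formylation would be the wrong polarity for so electron-poor a ring. The forward step must keep 10 cold, so that it neither collapses to an aryne by loss of an ortho bromine nor exchanges bromine with unreacted 8.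

**8 ⇒ 6 + 7 (the C2–Br bond).** The dimethyl ether 6 has two C–H, and they are equivalent, each para to one methoxy oxygen, so bromination with 7 can give only one monobromide. The bromination is placed before the formylation on purpose. Formylating 6 first would need an electrophile to attack a ring that carries two bromines and two methoxy groups twisted out of conjugation by their neighbours. It would also leave the last bromination next to a formyl group on a free catechol, where ipso attack and oxidation threaten. Bromine first avoids both and creates the acidic C–H used in the previous disconnection. The forward reaction has to stop after one substitution.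

**6 ⇒ 4 (the two O–CH3 bonds, through monoether 5).** The catechol 4 is masked as its dimethyl ether so that it survives Lewis-acidic bromination and the lithium amide base. Methyl is chosen because it is small enough to go onto hydroxyls that each have two ortho neighbours, and because it comes off in one operation at the end. The forward reaction is a double O-alkylation under mild base with exclusion of air.

**4 ⇒ 2 (change of oxidation level, through 3).** The catechol 4 is the dehydrogenation product of the cis-diol 2. No skeletal bond is cut; one carbinol carbon is oxidised to the ketone 3, which enolises to the arene. The forward reaction has to be an oxidation under neutral conditions, because acid would dehydrate 2 to a phenol and throw away one of the two oxygens. The dehydrogenase of the same bacterial pathway does exactly this.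

**2 ⇒ 1 (the bonds C4–O and C5–O).** Both oxygens are removed from one CH–CH edge, which leads back to the commodity arene 1. This is the only disconnection that places two oxygens between the two bromines in one step and with no directing group. It works because the four C–H of 1 form two equivalent edges, so one diol results, and it is meso. The forward reaction must add both oxygen atoms of air to two adjacent C–H carbons, and not to a bromine-bearing carbon, and must stop at the diol.

## Alternatives that were turned down

**Alternative 1:** The ring is cut at C1–C6 and C2–C3. C1 and C2 would come from the bromoalkyne 1-bromo-3,3-diethoxyprop-1-yne A2, and C3 to C6 from the diene 2,5-dibromo-3,4-dimethoxythiophene 1,1-dioxide A1. In the forward direction A1 and A2 would combine in a [4+2] cycloaddition, and the bridged adduct would lose its sulfonyl bridge by cheletropic extrusion. That closes the benzene ring and gives 2,3,6-tribromo-4,5-dimethoxybenzaldehyde diethyl acetal A3, from which acetal hydrolysis and ether cleavage would lead to the target.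
- For it: all six substituents of A3 arrive in one convergent step, the diene A1 is symmetric so the orientation of the alkyne A2 does not matter, and neither an electrophilic bromination nor an organolithium step is needed. On convergence it is stronger than the chosen route, and its step count is about the same.
- Against it: thiophene dioxides are electron-poor dienes that react best with electron-rich or strained partners, whereas A2 is a hindered, electronically unactivated bromoalkyne. The cycloaddition to A3 would need heat, under which thiophene dioxides dimerise and bromoalkynes decompose. The S-oxidation that makes A1 would also have to stop cleanly at the dioxide on a thiophene with two donor groups.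
- Comparison: the chosen strategy offers a key step of an established reaction class and a line of symmetric intermediates, at the price of being linear and needing a fermentation.

**Alternative 2:** Here the two C–Br bonds at C2 and C3 are cut. An ortho-silylaryl triflate such as 4-bromo-3-(dimethoxymethyl)-5,6-dimethoxy-2-(trimethylsilyl)phenyl trifluoromethanesulfonate A4 would be treated with fluoride to give the aryne 1-bromo-6-(dimethoxymethyl)-2,3-dimethoxy-4,5-didehydrobenzene A5, whose triple bond is C2≡C3 of the target. Bromide would add, and the resulting aryl anion would take bromine from a positive-bromine donor, giving 2,3,6-tribromo-4,5-dimethoxybenzaldehyde dimethyl acetal A6. After A6 only deprotection would remain.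
- For it: both new substituents are bromine, so the direction of addition to the unsymmetrical aryne A5 is irrelevant. The conditions are mild and no fermentation is needed, so in an ordinary laboratory the step is at least as easy to run as the chosen key step.
- Against it: A4 is itself a hexasubstituted benzene with five different groups in fixed order, so nearly the whole regiochemical problem of the target has to be solved beforehand, in an estimated six or more steps. On the way to A6 the aryl anion is flanked on both sides and strongly basic, so protonation competes with bromination. Fluoride competes with bromide for A5, and bromide is a weak nucleophile towards arynes.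
- Comparison: the chosen route reaches the same pattern in six steps, because symmetry and not a pre-built precursor decides every position.

**Alternative 3:** The ring is cut at C3–C4 and C5–C6. The catechol carbons C4 and C5 would come from di-tert-butoxyethyne A8, and C6, C1, C2 and C3 from methyl 2,4,5-tribromothiophene-3-carboxylate 1,1-dioxide A7. A [4+2] cycloaddition followed by loss of the sulfonyl bridge would close the benzene ring and give methyl 2,3,6-tribromo-4,5-di-tert-butoxybenzoate A9.
- For it: the electron demand is ideal, since A7 carries a sulfone, an ester and three bromines and A8 is a very electron-rich alkyne. The alkyne is symmetric, so there is no regiochemistry, and the tert-butyl ethers of A9 come off with mild acid. As a bond construction this key step is probably more reliable than the dioxygenation of the chosen route, and its final deprotection is milder.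
- Against it: A8 is not commercial, needs its own multistep preparation and fragments on warming. A7 requires forcing S-oxidation of a very electron-poor thiophene. C1 arrives in A9 as an ester between two ortho bromines and must be brought to the aldehyde level by reduction and reoxidation or a delicate partial reduction. The count is nine or more steps over two branches.
- Comparison: the chosen strategy starts from a commodity arene, is six steps long and brings C1 in at the aldehyde oxidation level.

Key step: step 1

## Route

Remark: the biocatalysts of steps 1 and 2 are assumed to be recombinant Escherichia coli strains carrying genes of the Pseudomonas putida toluene pathway (todC1C2BA for step 1, todD for step 2). They are catalysts and are not counted as starting materials.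

Step 1
Reactants: 1 1,4-dibromobenzene
Product: 2 (1R,2S)-3,6-dibromocyclohexa-3,5-diene-1,2-diol (cis-diol; meso)
Conditions: E. coli whole cells expressing toluene dioxygenase (todC1C2BA), glucose, air, phosphate buffer pH 7.2, 30 °C, 1 fed in liquid paraffin; EtOAc extraction at pH ≥ 7
Reagents that add atoms: dioxygen, O=O
Why: Toluene dioxygenase is a Rieske non-haem iron dioxygenase: two electrons from NADH pass through the reductase and the [2Fe-2S] ferredoxin to the oxygenase, whose mononuclear iron centre binds O2 side-on and delivers both oxygen atoms to two adjacent arene carbons from one face, without an arene oxide. The closest known reaction type is this same whole-cell cis-dihydroxylation of halobenzenes and para-dihalobenzenes. No ring is closed; the step only breaks the aromaticity of 1. The two new stereocentres (C1 and C2 of 2, the later C5 and C4 of the target) are set cis because both oxygens come from the same enzyme-bound O2. Since both CH–CH edges of 1 are equivalent, 2 should form as a single meso compound and enantioselectivity plays no role. The selectivity that is needed is site selectivity for a CH–CH edge over a bromine-bearing carbon, where attack would end in loss of bromide; the preference of the enzyme for the unsubstituted edge next to a halogen secures it, and either edge gives the same product. Over-oxidation should not occur because the host lacks the diol dehydrogenase and 2 is no longer an arene.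

Step 2
Reactants: 2 (1R,2S)-3,6-dibromocyclohexa-3,5-diene-1,2-diol
Product: 4 3,6-dibromobenzene-1,2-diol, via 2,5-dibromo-6-hydroxycyclohexa-2,4-dien-1-one 3 (not isolated)
Conditions: resting E. coli cells expressing toluene cis-dihydrodiol dehydrogenase (todD), air, phosphate buffer pH 7.4, 30 °C; then pH 4, ascorbic acid, EtOAc
Reagents that add atoms: none
Why: NAD+-dependent dehydrogenation of one of the two enantiotopic carbinol carbons gives hydroxy dienone 3, which enolises at once to the aromatic catechol 4; this is the second enzyme of the toluene pathway and the known way from arene cis-dihydrodiols to catechols, with NAD+ recycled by respiration. The neutral medium avoids the acid-catalysed dehydration that would cost one oxygen, and the two stereocentres of 2 disappear here.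

Step 3
Reactants: 4 3,6-dibromobenzene-1,2-diol
Product: 6 1,4-dibromo-2,3-dimethoxybenzene, via 3,6-dibromo-2-methoxyphenol 5 (not isolated)
Conditions: MeI, K2CO3, acetone, reflux, N2
Reagents that add atoms: iodomethane, CI
Why: Williamson ether synthesis; the ortho-bromine atoms make both hydroxyls acidic enough for K2CO3, methyl is small enough for the flanked oxygens, and exclusion of air suppresses autoxidation of the catecholate.

Step 4
Reactants: 6 1,4-dibromo-2,3-dimethoxybenzene; 7 bromine
Product: 8 1,2,5-tribromo-3,4-dimethoxybenzene
Conditions: Br2 (1.05 equiv), FeBr3 (cat.), CH2Cl2, 0 °C → rt
Reagents that add atoms: bromine (compound 7), BrBr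
Why: Lewis-acid-catalysed electrophilic aromatic bromination; the two C–H of 6 are equivalent and each is para to one methoxy oxygen, so only one monobromide can form, and the new bromine lowers the reactivity towards a second substitution.

Step 5
Reactants: 8 1,2,5-tribromo-3,4-dimethoxybenzene; 9 N,N-dimethylformamide
Product: 12 2,3,6-tribromo-4,5-dimethoxybenzaldehyde, via (2,3,6-tribromo-4,5-dimethoxyphenyl)lithium 10 (not isolated), via lithium (dimethylamino)(2,3,6-tribromo-4,5-dimethoxyphenyl)methanolate 11 (not isolated)
Conditions: LiN(i-Pr)2 (1.1 equiv), THF, −78 °C; DMF, −78 → 0 °C; then H2O
Reagents that add atoms: N,N-dimethylformamide (compound 9), CN(C)C=O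
Why: Deprotonative metalation followed by formylation: the only C–H of 8 lies between two bromines, which make it strongly acidic, and lithium diisopropylamide removes it at −78 °C without halogen–lithium exchange. Aryllithium 10 adds to 9 to give hemiaminolate 11 (racemic at the new carbon, which becomes the formyl carbon), and water releases the aldehyde; the same sequence is the standard way from 1,3-dibromoarenes to 2,6-dibromobenzaldehydes.

Step 6
Reactants: 12 2,3,6-tribromo-4,5-dimethoxybenzaldehyde
Product: 14 2,3,6-tribromo-4,5-dihydroxybenzaldehyde, via 2,4,6,7-tetrabromo-1,3,2-benzodioxaborole-5-carbaldehyde 13 (not isolated)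
Conditions: BBr3 (3 equiv), CH2Cl2, −78 °C → rt; then H2O
Reagents that add atoms: none
Why: Lewis-acid ether cleavage: BBr3 binds each methoxy oxygen and bromide removes the methyl group by SN2, giving the cyclic aryl borate 13, which water hydrolyses to the catechol. The aldehyde is only complexed reversibly and the aryl bromides are inert, and the acidic work-up keeps the catechol from air oxidation.

## Compound list

1 | 1,4-dibromobenzene | Brc1ccc(Br)cc1 | starting material
2 | (1R,2S)-3,6-dibromocyclohexa-3,5-diene-1,2-diol (cis, meso) | O[C@@H]1[C@H](O)C(Br)=CC=C1Br | intermediate
3 | 2,5-dibromo-6-hydroxycyclohexa-2,4-dien-1-one (configuration at C6 not defined, lost on enolisation) | O=C1C(Br)=CC=C(Br)C1O | intermediate (not isolated)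
4 | 3,6-dibromobenzene-1,2-diol | Oc1c(O)c(Br)ccc1Br | intermediate
5 | 3,6-dibromo-2-methoxyphenol | COc1c(O)c(Br)ccc1Br | intermediate (not isolated)
6 | 1,4-dibromo-2,3-dimethoxybenzene | COc1c(OC)c(Br)ccc1Br | intermediate
7 | bromine | BrBr | starting material
8 | 1,2,5-tribromo-3,4-dimethoxybenzene | COc1c(OC)c(Br)c(Br)cc1Br | intermediate
9 | N,N-dimethylformamide | CN(C)C=O | starting material
10 | (2,3,6-tribromo-4,5-dimethoxyphenyl)lithium | [Li]c1c(Br)c(Br)c(OC)c(OC)c1Br | intermediate (not isolated)
11 | lithium (dimethylamino)(2,3,6-tribromo-4,5-dimethoxyphenyl)methanolate (racemic) | [Li]OC(N(C)C)c1c(Br)c(Br)c(OC)c(OC)c1Br | intermediate (not isolated)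
12 | 2,3,6-tribromo-4,5-dimethoxybenzaldehyde | O=Cc1c(Br)c(Br)c(OC)c(OC)c1Br | intermediate
13 | 2,4,6,7-tetrabromo-1,3,2-benzodioxaborole-5-carbaldehyde | O=Cc1c(Br)c(Br)c2OB(Br)Oc2c1Br | intermediate (not isolated)
14 | 2,3,6-tribromo-4,5-dihydroxybenzaldehyde | O=Cc1c(Br)c(O)c(O)c(Br)c1Br | target

## Step count and risk

Total step count: 6. Longest linear sequence: 6 steps, from 1 to 14.

**Step 1 (key step).** The most likely failure is poor turnover. Compound 1 is a crystalline, nearly water-insoluble, para-disubstituted substrate that should bind more slowly than a monohalobenzene and is toxic to the cells. The diol may also dehydrate if the broth or the extract turns acidic.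

Fallback: the oxygens are introduced chemically by two directed metalations, setting out from 1 and returning at 5. Lithium diisopropylamide in THF at −78 °C deprotonates 1 next to bromine to give (2,5-dibromophenyl)lithium F1. This is trapped with B(OMe)3 as dimethyl (2,5-dibromophenyl)boronate F2 and oxidised with H2O2/AcOH to 2,5-dibromophenol F3. Methylation (MeI, K2CO3, acetone) gives 1,4-dibromo-2-methoxybenzene F4, whose C–H between the methoxy group and a bromine is the most acidic one. A second deprotonation gives (3,6-dibromo-2-methoxyphenyl)lithium F5, borylation gives dimethyl (3,6-dibromo-2-methoxyphenyl)boronate F6, and oxidation gives 5, which is methylated to 6 as in step 3.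

**Step 2.** The dehydrogenase may accept a diol with bromine on both flanking carbons only slowly. The catechol may inhibit or poison the cells, may be oxidised by air, and the diol may dehydrate during the acidic work-up.

Fallback: a chemical oxidation through the quinone level, setting out from 2 and returning at 4. 2-Iodoxybenzoic acid (IBX, about 2.5 equiv) in DMSO at room temperature oxidises one allylic carbinol. The catechol that forms by way of 3 is oxidised further to 3,6-dibromocyclohexa-3,5-diene-1,2-dione F7, and a wash with aqueous Na2S2O4 reduces this quinone to 4.

**Step 4.** Compound 6 is only weakly activated, because both methoxy groups are forced out of the ring plane. The conversion may therefore be sluggish, and forcing it invites a second bromination or ether cleavage by the hydrogen bromide formed.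

Fallback: the bromine is introduced on the free catechol, whose hydroxyls are coplanar and activate the para positions strongly, setting out from 4 and returning at 8. Br2 (1 equiv) in AcOH at room temperature should give 3,4,6-tribromobenzene-1,2-diol F8. Double O-methylation under the conditions of step 3, through the two monoethers 3,4,6-tribromo-2-methoxyphenol F9 and 3,5,6-tribromo-2-methoxyphenol F10, gives 8.

**Step 5.** Aryllithium 10 has bromine on both neighbouring carbons. Above −78 °C it may lose lithium bromide to an aryne, and if deprotonation is incomplete it may exchange bromine with unreacted 8 and scramble the halogen pattern. Addition to 9 may also be slow for steric reasons.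

Fallback: electrophilic formylation before the third bromine, setting out from 6 and returning at 14. Rieche formylation (Cl2CHOMe, TiCl4, CH2Cl2, 0 °C to reflux) at either of the two equivalent C–H passes through 1,4-dibromo-5-[chloro(methoxy)methyl]-2,3-dimethoxybenzene F11, which water hydrolyses to 2,5-dibromo-3,4-dimethoxybenzaldehyde F12. BBr3 demethylation through 2,4,7-tribromo-1,3,2-benzodioxaborole-5-carbaldehyde F13 gives 2,5-dibromo-3,4-dihydroxybenzaldehyde F14. Br2 in AcOH then brominates the last C–H, which is para to one hydroxyl, and gives 14. The weak point of this sequence is the low nucleophilicity of 6 in the formylation.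

## Further compounds

F1 | step 1 | (2,5-dibromophenyl)lithium | [Li]c1cc(Br)ccc1Br
F2 | step 1 | dimethyl (2,5-dibromophenyl)boronate | COB(OC)c1cc(Br)ccc1Br
F3 | step 1 | 2,5-dibromophenol | Oc1cc(Br)ccc1Br
F4 | step 1 | 1,4-dibromo-2-methoxybenzene | COc1cc(Br)ccc1Br
F5 | step 1 | (3,6-dibromo-2-methoxyphenyl)lithium | [Li]c1c(OC)c(Br)ccc1Br
F6 | step 1 | dimethyl (3,6-dibromo-2-methoxyphenyl)boronate | COB(OC)c1c(OC)c(Br)ccc1Br
F7 | step 2 | 3,6-dibromocyclohexa-3,5-diene-1,2-dione | O=C1C(=O)C(Br)=CC=C1Br
F8 | step 4 | 3,4,6-tribromobenzene-1,2-diol | Oc1c(O)c(Br)c(Br)cc1Br
F9 | step 4 | 3,4,6-tribromo-2-methoxyphenol | COc1c(O)c(Br)cc(Br)c1Br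
F10 | step 4 | 3,5,6-tribromo-2-methoxyphenol | COc1c(O)c(Br)c(Br)cc1Br
F11 | step 5 | 1,4-dibromo-5-[chloro(methoxy)methyl]-2,3-dimethoxybenzene (racemic) | COC(Cl)c1cc(Br)c(OC)c(OC)c1Br
F12 | step 5 | 2,5-dibromo-3,4-dimethoxybenzaldehyde | O=Cc1cc(Br)c(OC)c(OC)c1Br
F13 | step 5 | 2,4,7-tribromo-1,3,2-benzodioxaborole-5-carbaldehyde | O=Cc1cc(Br)c2OB(Br)Oc2c1Br
F14 | step 5 | 2,5-dibromo-3,4-dihydroxybenzaldehyde | O=Cc1cc(Br)c(O)c(O)c1Br
A1 | alternative 1 | 2,5-dibromo-3,4-dimethoxythiophene 1,1-dioxide | COC1=C(Br)S(=O)(=O)C(Br)=C1OC
A2 | alternative 1 | 1-bromo-3,3-diethoxyprop-1-yne | CCOC(OCC)C#CBr
A3 | alternative 1 | 2,3,6-tribromo-4,5-dimethoxybenzaldehyde diethyl acetal | CCOC(OCC)c1c(Br)c(Br)c(OC)c(OC)c1Br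
A4 | alternative 2 | 4-bromo-3-(dimethoxymethyl)-5,6-dimethoxy-2-(trimethylsilyl)phenyl trifluoromethanesulfonate | COC(OC)c1c(Br)c(OC)c(OC)c(OS(=O)(=O)C(F)(F)F)c1[Si](C)(C)C
A5 | alternative 2 | 1-bromo-6-(dimethoxymethyl)-2,3-dimethoxy-4,5-didehydrobenzene | COC(OC)C1=C(Br)C(OC)=C(OC)C#C1
A6 | alternative 2 | 2,3,6-tribromo-4,5-dimethoxybenzaldehyde dimethyl acetal | COC(OC)c1c(Br)c(OC)c(OC)c(Br)c1Br
A7 | alternative 3 | methyl 2,4,5-tribromothiophene-3-carboxylate 1,1-dioxide | COC(=O)C1=C(Br)S(=O)(=O)C(Br)=C1Br
A8 | alternative 3 | di-tert-butoxyethyne | CC(C)(C)OC#COC(C)(C)C
A9 | alternative 3 | methyl 2,3,6-tribromo-4,5-di-tert-butoxybenzoate | COC(=O)c1c(Br)c(Br)c(OC(C)(C)C)c(OC(C)(C)C)c1Br
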